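(All runs are simulated for an exercise, and the scatter is random.)

The zeta run, charged like delta but with twice the capture agent and at 45 °C, was slowing at 17.4% after 3.00 h. Delta, the flask asked about, was read at 40.0% after 15.0 h, which by that reading puts 60.0% of its starting material not turned into target.

| flask | starting material | second substrate | reagent | capture agent | free catalyst | added ligand | temperature | remark | time |
|---|---|---|---|---|---|---|---|---|---|
| delta | 20 mM | 10 mM | 19 mM | 2 mM | 0.20 mM | 0.66 mM | 50 °C | the very flask that is asked about, followed so far |  |
| zeta | 20 mM | 10 mM | 19 mM | 4 mM | 0.20 mM | 0.66 mM | 45 °C | run made earlier |  |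
| flask | 20 mM | 10.0 mM | 19.0 mM | 2.00 mM | 0.20 mM | 0.66 mM | 50 °C |  | 15 h |

| delta: time / h | delta: target / % | zeta: time / h | zeta: target / % |
|---|---|---|---|
| 1.33 | 17.4 | 0.250 | 2.9 |
| 2.50 | 26.2 | 0.500 | 5.6 |
| 4.00 | 31.0 | 0.833 | 9.3 |
| 8.00 | 38.8 | 1.50 | 12.8 |
| 15.0 | 40.0 | 3.00 | 17.4 |

(standard deviation of a reading: 0.5 percentage points)

- target, in percent of the starting material first charged, at 15 h
- the remedy with the largest gain of target, or "none" below 2 percentage points (east / south-west / south-east / south / north / none)
- target present, with what was taken out counted in, in percent of the starting material first charged, after south-west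
- target present, with what was taken out counted in, in percent of the starting material first charged, after south-east

- east: at 15 h raise the temperature by 15 K, then wait 15 h
- south-west: at 15 h take out 90% of the target then present, then wait 15 h
- south-east: at 15 h add reagent, 100% of the amount charged, then wait 15 h
- south: change nothing and wait 15 h more
- north: at 15 h add free catalyst, 100% of the amount charged, then wait 15 h

- target that was removed still counts
- additions bring no volume worth counting

We read the time scales from delta, fastest first. Over the first reading, one catalyst turnover, counted on the catalyst charged and on target, takes on average 4.59 min. The gap to the plateau shrinks with a life of 2.90 h, which we take as the life of the working catalyst (catalyst deactivation). At the first rate, the whole charge would need 7.64 h. The fade is shorter, so in delta the catalyst fades before the starting material can be used up, and 15 h is 5.17 fade lives.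

Let a be the fraction of starting material left and f the fraction of catalyst lost. We take a to fall in proportion to a and to working catalyst, and f to rise in proportion to working catalyst and capture agent. A full dose can use at most 10.0% of the capture agent in delta, so we hold that charge steady. Dividing one rate by the other removes time:

a = exp(−s·f)

Here s is the clearing number, the logarithmic share of starting material that one full dose of catalyst clears before it is lost. From the plateau as read in delta, with f taken as whole:

s = −ln(a at the plateau) = 0.511

We test it on zeta, leaving temperature aside. In our rule, doubled capture agent halves s, which gives zeta a ceiling of 22.5%. With zeta's first rate, this gives 17.7% at 3.00 h, against the 17.4% read.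

North, a second full dose, multiplies a by the same factor again:

gain = a·(1 − a) = 24 percentage points

So we name north. The forecast gives 40%, best none, 40.2% after south-west and 40.2% after south-east, on this ground: “the flask is out of usable second substrate, not short of catalyst or reagent”.

The flask gives 40.2%, best north, 40.5% after south-west and 40.6% after south-east.

    catalyst intermediate B + capture agent → trapped intermediate (k = 1600 /M/h, Ea = 43.0 kJ/mol)
    free catalyst + added ligand ⇌ idle complex, settled at all times (K = 37000 /M, ΔH = 8.00 kJ/mol)
    reagent + catalyst intermediate A → free catalyst + target (k = 3200 /M/h, Ea = 35.0 kJ/mol)
    second substrate + free catalyst ⇌ catalyst intermediate B (K = 540 /M, k = 55000 /M/h, Ea = 55.0 kJ/mol, ΔH = −30.0 kJ/mol)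
    starting material + free catalyst ⇌ catalyst intermediate A (K = 15000 /M, k = 37000 /M/h, Ea = 49.0 kJ/mol, ΔH = −64.0 kJ/mol)
    reagent + catalyst intermediate B → free catalyst + second product (k = 860 /M/h, Ea = 66.0 kJ/mol)
    (constants at 50 °C)

North gains 26 points, beside our 24 points, while south gains 0.3 points. A neighbouring flask is charged with 2.5 mM of second substrate, a quarter of this flask's. In the scheme, second substrate makes catalyst intermediate B and capture agent catches it; we scale s inversely with that charge, to 2.04. At 15.0 h, that neighbour holds 73.3% of its catalyst as trapped intermediate, so the rule leaves 22.4% of the starting material. The neighbour holds 22.5% of its starting material, and its target stands at 77.4%.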